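- Start from target, since that is what you want from gamma against theta; your hunch was that feed time and cold dosing hardly matter, so test it on the numbers below.

all flasks: solid substrate 0.15 M

| run | partner | protic impurity | temperature | remark | time |
|---|---|---|---|---|---|
| south | 0.50 equiv (fed, over 10 min) | 0.015 M | −15 °C | run made earlier; the fed solution adds 1.0 times the starting volume |  |
| south-east | 2 equiv (fed, over 10 min) | 0.015 M | 2 °C | run made earlier; the fed solution adds 1.0 times the starting volume |  |
| east | 1 equiv (fed, over 10 min) | 0.030 M | −15 °C | run made earlier; the fed solution adds 1.0 times the starting volume |  |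
| gamma | 1.00 equiv (fed, over 5.0 min) | 0.0150 M |  | at 15 °C throughout; the fed solution adds 1.0 times the starting volume | 40 min |
| theta | 1.00 equiv (fed, over 10 min) | 0.0150 M |  | at −10 °C until 10 min, from then on at 15 °C; the fed solution adds 1.0 times the starting volume | 40 min |

| run | time / min | target / % | side product / % |
|---|---|---|---|
| south | 8.00 | 0 | 0 |
| south | 15.0 | 3.1 | 1.0 |
| south | 25.0 | 7.8 | 0 |
| south | 30.0 | 11.7 | 0.1 |
| south | 40.0 | 14.6 | 0 |
| south-east | 2.00 | 1.6 | 0.7 |
| south-east | 6.00 | 8.8 | 0 |
| south-east | 12.0 | 34.9 | 7.6 |
| south-east | 15.0 | 42.0 | 9.3 |
| south-east | 20.0 | 42.8 | 22.4 |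
| east | 4.00 | 0.9 | 0.8 |
| east | 10.0 | 5.6 | 0.5 |
| east | 20.0 | 12.0 | 2.4 |
| east | 30.0 | 19.0 | 1.9 |
| east | 40.0 | 27.9 | 0 |

(standard deviation of a reading: 1 percentage point)

- the winner by share of target in all that became target or side product; "neither" if no more than 2 percentage points parts them (gamma / theta / neither)
- share of target in all that became target or side product, gamma
- share of target in all that became target or side product, theta

- amounts are per litre of the starting volume; all of the dose is in the solution fed
- solid substrate is a solid; its amount is given per volume of the solution
- what was read earlier has a scatter of 1 percentage point, one standard deviation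
- at the start none of the solid substrate is in solution
- what has only dissolved of solid substrate counts as not reacted

- Read the uptake of partner from east, counting one partner per target, where target climbs from 5.6% at 10.0 min to 27.9% at 40.0 min: that is 1.11 mM/min at −15 °C, a rough reading.
- South-east, between 6.00 min and 12.0 min, reads 6.52 mM/min at 2 °C, with twice the partner of east and half its protic impurity.
- Divide the partner out and leave the protic impurity unreckoned. The two readings then put a rough factor of 2.93 on warming from −15 °C to 2 °C.
- Scale geometrically with temperature, accepting that gamma lies beyond the runs: reckon the uptake at 7.42 mM/min at 15 °C and 1.53 mM/min at −10 °C.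
- Multiply by the feed times, gamma's being half of theta's. By this reckoning gamma takes up 24.7% of its partner during the feed, theta 10.2%.
- Put what remains into the final volume: reckon gamma at 56.5 mM, theta at 67.4 mM.
- Carry this [partner] at the end of the feed, the standing partner, to the next flask.
- My call: theta wins the selectivity by more than 2 percentage points, with a larger standing partner than gamma and a cold feed. East, also cold, reads target 27.9% against side product 0% at 40.0 min, each with a scatter of 1 point.
- The forecast reads neither, with gamma at 62% (47% to 78%) and theta at 63.5% (48% to 80%), on the view that “Theta's cold feed gives only a small, cleaner head start”, which differs from my call.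
- The flasks give theta as winner: gamma 41.0%, theta 49.0%.

    starting material + partner → target (k = 0.900 /M/min, Ea = 56.0 kJ/mol)
    solid substrate ⇌ starting material, rate k2*(cs2 - [starting material]) while solid is left; crystals form when [starting material] > cs2 (solubility = 20.0 mM, k = 0.860 /min)
    partner + intermediate A → intermediate C (k = 0.860 /M/min, Ea = 52.0 kJ/mol)
    intermediate D → side product (k = 0.0450 /min, Ea = 82.0 kJ/mol)
    starting material + protic impurity → quenched substrate (k = 5.40 /M/min, Ea = 60.0 kJ/mol)
    partner + intermediate A ⇌ intermediate B (K = 0.960 /M, k = 2.20 /M/min, Ea = 39.0 kJ/mol, ΔH = −31.0 kJ/mol)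
    starting material → intermediate A (k = 0.0570 /min, Ea = 75.0 kJ/mol)
    partner + intermediate C → intermediate D (k = 1.10 /M/min, Ea = 46.0 kJ/mol)
    (constants at −10 °C)

- Compare the feeds. At 10.0 min theta ended its cold feed with side product at 0.0177% and [partner] at 68.4 mM, against the reckoned 67.4 mM; at 40.0 min it held target 25.7% and side product 26.8%. At 5.00 min gamma ended its warm feed with side product at 3.13% and [partner] at 52.1 mM, against the reckoned 56.5 mM; at 40.0 min it held target 20.2% and side product 29.1%. Now take gamma's neighbour with 0.60 M of solid substrate: gamma's reckoned uptake fraction gives it a standing partner of 226 mM, and its share of target is 57.0%.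

Readings and results were generated by integration with made-up constants; scatter was added.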